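Decide first which clock to hold this run against: a fixed fraction of the substrate per minute, or a fixed amount per minute.

all flasks: free catalyst 0.15 mM

| charge | substrate | partner | temperature | remark | time |
|---|---|---|---|---|---|
| beta | 0.22 M | 0.45 M | 110 °C | run made earlier |  |
| violet | 0.15 M | 0.450 M | 110 °C |  | 6.0 min |
| grey | 0.15 M | 0.450 M | 130 °C |  | 6.0 min |

beta run (percent of the substrate charged)

| time / s | product / % |
|---|---|
| 10.0 | 1.4 |
| 15.0 | 2.2 |
| 25.0 | 2.4 |
| 40.0 | 5.5 |
| 60.0 | 7.8 |
| 120 | 14.3 |

(each reading ± 0.5 percentage points)

- the best flask by amount of product, in percent of the substrate charged; "all alike" if 1.5 percentage points covers them all (violet / grey / all alike)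
- amount of product at the end, in percent of the substrate charged, violet
- amount of product at the end, in percent of the substrate charged, grey

- the earlier runs do not show what temperature does; that part of a forecast is a guess

The beta run leaves two simple views standing. The first chemist takes it as first order in substrate, so 14.3 % in 120 s gives a constant fraction per time, 0.0772 min⁻¹, and on that view violet reaches 37.1 % in 6.0 min. The second chemist, whose reckoning is mine, takes it as zero order in substrate, with the catalyst occupied and the molar rate constant: 14.3 % of 0.22 M in 120 s is 15.7 mM min⁻¹, a reading that carries the scatter. The charged c(substrate) divided by that rate is then the emptying time, 9.54 min for violet, so on this view violet reaches 62.9 %. Drawn through the last beta reading, the two curves differ at 60.0 s by 0.28 percentage points, less than the scatter of 0.5 points, so the readings do not choose between them.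

Temperature is a guess for both chemists, but the views part over it. At 130 °C, a speed-up of 1.59 empties grey within 6.0 min on my view and gives 52.1 % on the first. I expect at least that speed-up, so I say 100% for grey.

The forecast starts from the first view, “Treated as first order in substrate”, and sets violet at 40 %, above that view's figure, grey at 72 %, and grey as the better flask.

The flasks give 59.0 % for violet and 100 % for grey, so grey is the better flask.

    partner + catalyst intermediate B → catalyst intermediate C (k = 17.0 M⁻¹ s⁻¹, Ea = 48.0 kJ mol⁻¹)
    substrate + free catalyst → catalyst intermediate A (k = 1900 M⁻¹ s⁻¹, Ea = 55.0 kJ mol⁻¹)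
    catalyst intermediate A ⇌ catalyst intermediate B (K = 0.980, k = 7.60 s⁻¹, Ea = 88.0 kJ mol⁻¹, ΔH = −36.0 kJ mol⁻¹)
    catalyst intermediate C → free catalyst + product (k = 5.60 s⁻¹, Ea = 72.0 kJ mol⁻¹)
    (constants at 110 °C)

Violet held 30.3 % product at 3.00 min and 59.0 % at 6.00 min, near the 62.9 % reckoned from 9.54 min, with free catalyst at 1.33 %; the first view keeps the beta run, where at 60.0 s its curve stands 0.28 points from mine. In grey, substrate, the limiting reagent, stood at 0 % by 6.00 min, and the 62.6 % product at 3.00 min gives an emptying time of 4.79 min, shorter than 9.54 min by a factor 1.99, above the 1.59 required. The neighbouring flask, grey read at 1.5 min, reckons to 31.3 % and held 32.6 %.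

The runs are calculated on assumed constants; noise was put on by code.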